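The two dihydrofuran rings fused to the central benzene ring are both (2R,3R) and their oxygens sit meta on that ring, each ortho to the carbon that carries C3; the target therefore derives from a C2-symmetric bis(dihydrobenzofuran) stilbene, closed last to the seven-membered ring by acid. The key step exploits this symmetry: a doubly benzylic dianion on a 1,3-difluoroarene adds to two molecules of 4-(methoxymethoxy)benzaldehyde (both C2–C3 bonds) and each alkoxide displaces its ortho fluoride (both ring O–aryl bonds), closing both rings in one flask. The precursor is a 2,6-dibenzyl-3,5-difluoro-4-silylphenyl oxazoline; the valinol oxazoline directs the benzylations, makes the stereoisomers separable and becomes the stilbene carbon.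

Key step: step 8

Remark: the tricyclic core is numbered as benzo[1,2-b:5,4-b']difuran (O1, C2, C3, C3a, C4, C4a, C5, C6, O7, C7a, C8, C8a); all phenols are carried as methoxymethyl (MOM) ethers so that one acid treatment at the end frees them and closes the last ring; compounds 8, 13 and 21 are taken as purchasable.

Step 1
Reactants: 1 2,3,5,6-tetrafluorobenzoic acid; 2 (S)-valinol
Product: 4 N-[(2S)-1-hydroxy-3-methylbutan-2-yl]-2,3,5,6-tetrafluorobenzamide, via 2,3,5,6-tetrafluorobenzoyl chloride 3 (not isolated)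
Conditions: (COCl)2, cat. DMF, CH2Cl2, 0 °C → rt; concentrate; then 2, Et3N, CH2Cl2, 0 °C
Reagents that add atoms: none
Why: Acid chloride formation followed by N-acylation of the amino alcohol, which is faster at nitrogen than at oxygen and far faster than SNAr on the fluoroarene at 0 °C; the valinol stereocentre is not involved.

Step 2
Reactants: 4 N-[(2S)-1-hydroxy-3-methylbutan-2-yl]-2,3,5,6-tetrafluorobenzamide
Product: 6 (4S)-4-isopropyl-2-(2,3,5,6-tetrafluorophenyl)-4,5-dihydro-1,3-oxazole, via hydroxy amide mesylate 5 (not isolated)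
Conditions: MsCl, Et3N, CH2Cl2, 0 → 40 °C
Reagents that add atoms: none
Why: O-Mesylation of the primary alcohol and 5-exo-tet displacement by the amide oxygen is the standard cyclodehydration of β-hydroxy amides to 2-oxazolines, and it does not touch the stereocentre.

Step 3
Reactants: 6 (4S)-4-isopropyl-2-(2,3,5,6-tetrafluorophenyl)-4,5-dihydro-1,3-oxazole
Product: 7 (4S)-4-isopropyl-2-[2,3,5,6-tetrafluoro-4-(trimethylsilyl)phenyl]-4,5-dihydro-1,3-oxazole
Conditions: LiN(i-Pr)2, Me3SiCl (present from the start), THF, −78 °C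
Reagents that add atoms: chlorotrimethylsilane C[Si](C)(C)Cl
Why: The only ring proton lies between two fluorines and is removed by the amide base at −78 °C, the aryllithium is silylated at once by the chlorosilane already in the flask before it can lose LiF, and the silyl group then blocks this most acidic position in steps 7 and 8.

Step 4
Reactants: 8 3,5-dihydroxybenzyl alcohol
Product: 9 [3,5-bis(methoxymethoxy)phenyl]methanol
Conditions: NaH (2.1 equiv), DMF, 0 °C; MOMCl (2.1 equiv), 0 °C → rt
Reagents that add atoms: chloromethyl methyl ether COCCl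
Why: Two equivalents of NaH form only the two phenoxides, which are O-alkylated by MOMCl (Williamson-type) while the less acidic benzylic alcohol stays protonated.

Step 5
Reactants: 9 [3,5-bis(methoxymethoxy)phenyl]methanol
Product: 10 1-(chloromethyl)-3,5-bis(methoxymethoxy)benzene
Conditions: PPh3, N-chlorosuccinimide, THF, 0 °C → rt
Reagents that add atoms: N-chlorosuccinimide O=C1CCC(=O)N1Cl
Why: Appel-type chlorination through the alkoxyphosphonium salt converts the benzylic alcohol into the chloride under neutral conditions that spare the MOM acetals.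

Step 6
Reactants: 10 1-(chloromethyl)-3,5-bis(methoxymethoxy)benzene
Product: 11 [3,5-bis(methoxymethoxy)benzyl]magnesium chloride (THF solution, used directly)
Conditions: Mg turnings (activated with a trace of 1,2-dibromoethane), THF, 0 °C → rt, slow addition
Reagents that add atoms: magnesium [Mg]
Why: Magnesium inserts into the benzylic C–Cl bond, slow addition at low concentration limits Wurtz coupling, and the MOM ethers are inert to the Grignard reagent.

Step 7
Reactants: 7 (4S)-4-isopropyl-2-[2,3,5,6-tetrafluoro-4-(trimethylsilyl)phenyl]-4,5-dihydro-1,3-oxazole; 11 [3,5-bis(methoxymethoxy)benzyl]magnesium chloride (2.6 equiv)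
Product: 12 (4S)-2-{2,6-bis[3,5-bis(methoxymethoxy)benzyl]-3,5-difluoro-4-(trimethylsilyl)phenyl}-4-isopropyl-4,5-dihydro-1,3-oxazole
Conditions: THF, 0 → 40 °C
Reagents that add atoms: none
Why: Oxazoline-directed SNAr, in which magnesium bound to the oxazoline nitrogen delivers the benzyl group to the ortho C–F carbon and the C=N unit takes up the Meisenheimer charge, replaces only the two fluorides ortho to the oxazoline and leaves the two next to silicon for step 8.

Step 8
Reactants: 12 (4S)-2-{2,6-bis[3,5-bis(methoxymethoxy)benzyl]-3,5-difluoro-4-(trimethylsilyl)phenyl}-4-isopropyl-4,5-dihydro-1,3-oxazole; 13 4-(methoxymethoxy)benzaldehyde (2.3 equiv)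
Product: 16 (4S)-2-[(2R,3R,5R,6R)-3,5-bis[3,5-bis(methoxymethoxy)phenyl]-2,6-bis[4-(methoxymethoxy)phenyl]-8-(trimethylsilyl)-2,3,5,6-tetrahydrobenzo[1,2-b:5,4-b']difuran-4-yl]-4-isopropyl-4,5-dihydro-1,3-oxazole, via dilithio derivative 14 (not isolated), via dilithium bis-alkoxide 15 (not isolated)
Conditions: LiN(i-Pr)2 (2.4 equiv), THF, −78 °C; 13, −78 °C; then DMPU, −78 → 60 °C; chromatographic separation of the diastereomers
Reagents that add atoms: none
Why: Proposed new method: LiN(i-Pr)2 removes one proton from each doubly benzylic CH2 group (each lies between the lithium-binding oxazoline and a C–F carbon), the dilithio compound 14 adds to two molecules of 13 to give the bis-alkoxide 15, and on warming with DMPU each alkoxide attacks the fluorine-bearing ring carbon ortho to its benzylic carbon and expels fluoride (addition–elimination, SNAr), so that the C2–C3 bond and the ring O–aryl bond of each dihydrofuran ring are made in one flask. The closest known reaction types are the lateral lithiation/aldehyde addition of ortho-benzyl aryl oxazolines, the intramolecular SNAr etherification of 2-(2-fluoroaryl)ethoxides to 2,3-dihydrobenzofurans and the tandem benzylic deprotonation/addition/SNAr route from 2-fluorotoluenes and nitriles to indoles; their union with an aldehyde, run twice on one ring, is the new element. Both dihydrofuran rings close in the 5-exo-trig mode. In each ring the 2,3-trans relation should result because aldehyde addition is reversible at the alkoxide stage and the alkoxide that places the two aryl groups anti closes faster, whereas the absolute sense at C3 is not set by a reagent, so the trans,trans product is expected as the (R,R,R,R), (S,S,S,S) and (R,R,S,S) isomers, which the (S)-oxazoline turns into diastereomers, and 16 is the (2R,3R,5R,6R) isomer isolated by chromatography. The step needs benzylic instead of aryl deprotonation and ring closure on C–F instead of on the oxazoline C=N carbon: the Me3Si group occupies the acidic position between the two fluorines, and fluoride loss is irreversible whereas alkoxide addition to the oxazoline is reversible. A 2,3-cis ring with the correct C3 configuration is not lost, since the acid of step 13 epimerises C2 through the ring-opened quinone methide.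

Step 9
Reactants: 16 (4S)-2-[(2R,3R,5R,6R)-3,5-bis[3,5-bis(methoxymethoxy)phenyl]-2,6-bis[4-(methoxymethoxy)phenyl]-8-(trimethylsilyl)-2,3,5,6-tetrahydrobenzo[1,2-b:5,4-b']difuran-4-yl]-4-isopropyl-4,5-dihydro-1,3-oxazole
Product: 19 (2R,3R,5R,6R)-3,5-bis[3,5-bis(methoxymethoxy)phenyl]-2,6-bis[4-(methoxymethoxy)phenyl]-8-(trimethylsilyl)-2,3,5,6-tetrahydrobenzo[1,2-b:5,4-b']difuran-4-carbaldehyde, via N-methyloxazolinium triflate 17 (not isolated), via N-methyloxazolidine 18 (not isolated)
Conditions: MeOTf, CH2Cl2, 0 °C → rt; NaBH4, THF/MeOH, 0 °C; oxalic acid, THF/H2O, rt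
Reagents that add atoms: water O
Why: N-Methylation turns the hindered oxazoline into an oxazolinium ion that NaBH4 reduces to the N,O-acetal, and mild aqueous acid then releases the aldehyde (the standard unmasking of aryl oxazolines) without touching the MOM ethers, the aryl silane or the four ring stereocentres, the auxiliary leaving as N-methylvalinol.

Step 10
Reactants: 19 (2R,3R,5R,6R)-3,5-bis[3,5-bis(methoxymethoxy)phenyl]-2,6-bis[4-(methoxymethoxy)phenyl]-8-(trimethylsilyl)-2,3,5,6-tetrahydrobenzo[1,2-b:5,4-b']difuran-4-carbaldehyde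
Product: 20 (2R,3R,5R,6R)-4-ethenyl-3,5-bis[3,5-bis(methoxymethoxy)phenyl]-2,6-bis[4-(methoxymethoxy)phenyl]-8-(trimethylsilyl)-2,3,5,6-tetrahydrobenzo[1,2-b:5,4-b']difuran
Conditions: Ph3PCH3Br, KOt-Bu, THF, 0 °C → rt
Reagents that add atoms: methyltriphenylphosphonium bromide [Br-].C[P+](c1ccccc1)(c1ccccc1)c1ccccc1
Why: Wittig methylenation with the small non-stabilised ylide tolerates the two ortho substituents, and the ylide is consumed by the aldehyde before it can act as a base at C3–H.

Step 11
Reactants: 21 4-bromoresorcinol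
Product: 22 1-bromo-2,4-bis(methoxymethoxy)benzene
Conditions: MOMCl, i-Pr2NEt, CH2Cl2, 0 °C → rt
Reagents that add atoms: chloromethyl methyl ether COCCl
Why: Both phenols are O-alkylated by MOMCl in the presence of the hindered amine base.

Step 12
Reactants: 20 (2R,3R,5R,6R)-4-ethenyl-3,5-bis[3,5-bis(methoxymethoxy)phenyl]-2,6-bis[4-(methoxymethoxy)phenyl]-8-(trimethylsilyl)-2,3,5,6-tetrahydrobenzo[1,2-b:5,4-b']difuran; 22 1-bromo-2,4-bis(methoxymethoxy)benzene
Product: 23 (2R,3R,5R,6R)-4-{(E)-2-[2,4-bis(methoxymethoxy)phenyl]ethenyl}-3,5-bis[3,5-bis(methoxymethoxy)phenyl]-2,6-bis[4-(methoxymethoxy)phenyl]-8-(trimethylsilyl)-2,3,5,6-tetrahydrobenzo[1,2-b:5,4-b']difuran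
Conditions: Pd2(dba)3 (cat.), [HP(t-Bu)3]BF4 (cat.), Cy2NMe, 1,4-dioxane, 90 °C
Reagents that add atoms: none
Why: Mizoroki–Heck reaction in which the electron-rich aryl bromide adds oxidatively to the bulky zerovalent palladium/P(t-Bu)3 catalyst, the aryl group is delivered to the unhindered terminal alkene carbon and β-hydride elimination gives the stilbene, whose geometry (E expected) is of no consequence for step 13.

Step 13
Reactants: 23 (2R,3R,5R,6R)-4-{(E)-2-[2,4-bis(methoxymethoxy)phenyl]ethenyl}-3,5-bis[3,5-bis(methoxymethoxy)phenyl]-2,6-bis[4-(methoxymethoxy)phenyl]-8-(trimethylsilyl)-2,3,5,6-tetrahydrobenzo[1,2-b:5,4-b']difuran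
Product: 25 target CNP0154047.1, via free octaphenol stilbene 24 (not isolated)
Conditions: conc. HCl, MeOH, 60 °C
Reagents that add atoms: none
Why: HCl in MeOH cleaves the eight MOM acetals and protodesilylates the aryl silane flanked by two ring oxygens, protonation of the 2,4-dihydroxystilbene 24 at the alkene carbon next to the central ring gives a benzylic cation stabilised by the ortho- and para-hydroxy groups, and the ortho carbon of a neighbouring 3,5-dihydroxyphenyl ring (the two are homotopic in C2-symmetric 24, so either closure gives 25) attacks it in a seven-membered Friedel–Crafts alkylation, the reaction type by which ε-viniferin-type stilbenes close to ampelopsin-B-type rings; the new centre should be R because the 2,4-dihydroxyphenyl group points outward in the closing transition state, pseudo-equatorial and anti to the dihydrofuran ring fused at the neighbouring carbon, and reversible ionisation lets the more stable epimer accumulate.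

Compound list
1 | 2,3,5,6-tetrafluorobenzoic acid | OC(=O)c1c(F)c(F)cc(F)c1F | starting material
2 | (S)-valinol, (2S)-2-amino-3-methylbutan-1-ol | CC(C)[C@H](N)CO | starting material
3 | 2,3,5,6-tetrafluorobenzoyl chloride (not isolated) | O=C(Cl)c1c(F)c(F)cc(F)c1F | intermediate
4 | N-[(2S)-1-hydroxy-3-methylbutan-2-yl]-2,3,5,6-tetrafluorobenzamide | CC(C)[C@H](NC(=O)c1c(F)c(F)cc(F)c1F)CO | intermediate
5 | (2S)-3-methyl-2-(2,3,5,6-tetrafluorobenzamido)butyl methanesulfonate (not isolated) | CC(C)[C@H](NC(=O)c1c(F)c(F)cc(F)c1F)COS(C)(=O)=O | intermediate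
6 | (4S)-4-isopropyl-2-(2,3,5,6-tetrafluorophenyl)-4,5-dihydro-1,3-oxazole | CC(C)[C@H]1COC(=N1)c1c(F)c(F)cc(F)c1F | intermediate
7 | (4S)-4-isopropyl-2-[2,3,5,6-tetrafluoro-4-(trimethylsilyl)phenyl]-4,5-dihydro-1,3-oxazole | CC(C)[C@H]1COC(=N1)c1c(F)c(F)c([Si](C)(C)C)c(F)c1F | intermediate
8 | 3,5-dihydroxybenzyl alcohol | OCc1cc(O)cc(O)c1 | starting material
9 | [3,5-bis(methoxymethoxy)phenyl]methanol | COCOc1cc(CO)cc(OCOC)c1 | intermediate
10 | 1-(chloromethyl)-3,5-bis(methoxymethoxy)benzene | COCOc1cc(CCl)cc(OCOC)c1 | intermediate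
11 | [3,5-bis(methoxymethoxy)benzyl]magnesium chloride | COCOc1cc(C[Mg]Cl)cc(OCOC)c1 | intermediate
12 | (4S)-2-{2,6-bis[3,5-bis(methoxymethoxy)benzyl]-3,5-difluoro-4-(trimethylsilyl)phenyl}-4-isopropyl-4,5-dihydro-1,3-oxazole | CC(C)[C@H]1COC(=N1)c1c(Cc2cc(OCOC)cc(OCOC)c2)c(F)c([Si](C)(C)C)c(F)c1Cc1cc(OCOC)cc(OCOC)c1 | intermediate
13 | 4-(methoxymethoxy)benzaldehyde | COCOc1ccc(C=O)cc1 | starting material
14 | dilithio derivative of 12, lithiated at both benzylic carbons (not isolated) | CC(C)[C@H]1COC(=N1)c1c(C([Li])c2cc(OCOC)cc(OCOC)c2)c(F)c([Si](C)(C)C)c(F)c1C([Li])c1cc(OCOC)cc(OCOC)c1 | intermediate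
15 | dilithium bis-alkoxide from addition of 14 to two molecules of 13, mixture of stereoisomers at the four new centres (not isolated) | CC(C)[C@H]1COC(=N1)c1c(C(c2cc(OCOC)cc(OCOC)c2)C(O[Li])c2ccc(OCOC)cc2)c(F)c([Si](C)(C)C)c(F)c1C(c1cc(OCOC)cc(OCOC)c1)C(O[Li])c1ccc(OCOC)cc1 | intermediate
16 | (4S)-2-[(2R,3R,5R,6R)-3,5-bis[3,5-bis(methoxymethoxy)phenyl]-2,6-bis[4-(methoxymethoxy)phenyl]-8-(trimethylsilyl)-2,3,5,6-tetrahydrobenzo[1,2-b:5,4-b']difuran-4-yl]-4-isopropyl-4,5-dihydro-1,3-oxazole | COCOc1ccc([C@@H]2Oc3c([Si](C)(C)C)c4c([C@@H](c5cc(OCOC)cc(OCOC)c5)[C@H](c5ccc(OCOC)cc5)O4)c(C6=N[C@@H](C(C)C)CO6)c3[C@H]2c2cc(OCOC)cc(OCOC)c2)cc1 | intermediate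
17 | N-methyloxazolinium triflate of 16 (not isolated) | COCOc1ccc([C@@H]2Oc3c([Si](C)(C)C)c4c([C@@H](c5cc(OCOC)cc(OCOC)c5)[C@H](c5ccc(OCOC)cc5)O4)c(C6=[N+](C)[C@@H](C(C)C)CO6)c3[C@H]2c2cc(OCOC)cc(OCOC)c2)cc1.[O-]S(=O)(=O)C(F)(F)F | intermediate
18 | N-methyloxazolidine from reduction of 17, aminal carbon unspecified (not isolated) | COCOc1ccc([C@@H]2Oc3c([Si](C)(C)C)c4c([C@@H](c5cc(OCOC)cc(OCOC)c5)[C@H](c5ccc(OCOC)cc5)O4)c(C6N(C)[C@@H](C(C)C)CO6)c3[C@H]2c2cc(OCOC)cc(OCOC)c2)cc1 | intermediate
19 | (2R,3R,5R,6R)-3,5-bis[3,5-bis(methoxymethoxy)phenyl]-2,6-bis[4-(methoxymethoxy)phenyl]-8-(trimethylsilyl)-2,3,5,6-tetrahydrobenzo[1,2-b:5,4-b']difuran-4-carbaldehyde | COCOc1ccc([C@@H]2Oc3c([Si](C)(C)C)c4c([C@@H](c5cc(OCOC)cc(OCOC)c5)[C@H](c5ccc(OCOC)cc5)O4)c(C=O)c3[C@H]2c2cc(OCOC)cc(OCOC)c2)cc1 | intermediate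
20 | (2R,3R,5R,6R)-4-ethenyl-3,5-bis[3,5-bis(methoxymethoxy)phenyl]-2,6-bis[4-(methoxymethoxy)phenyl]-8-(trimethylsilyl)-2,3,5,6-tetrahydrobenzo[1,2-b:5,4-b']difuran | COCOc1ccc([C@@H]2Oc3c([Si](C)(C)C)c4c([C@@H](c5cc(OCOC)cc(OCOC)c5)[C@H](c5ccc(OCOC)cc5)O4)c(C=C)c3[C@H]2c2cc(OCOC)cc(OCOC)c2)cc1 | intermediate
21 | 4-bromoresorcinol | Oc1ccc(Br)c(O)c1 | starting material
22 | 1-bromo-2,4-bis(methoxymethoxy)benzene | COCOc1ccc(Br)c(OCOC)c1 | intermediate
23 | (2R,3R,5R,6R)-4-{(E)-2-[2,4-bis(methoxymethoxy)phenyl]ethenyl}-3,5-bis[3,5-bis(methoxymethoxy)phenyl]-2,6-bis[4-(methoxymethoxy)phenyl]-8-(trimethylsilyl)-2,3,5,6-tetrahydrobenzo[1,2-b:5,4-b']difuran | COCOc1ccc([C@@H]2Oc3c([Si](C)(C)C)c4c([C@@H](c5cc(OCOC)cc(OCOC)c5)[C@H](c5ccc(OCOC)cc5)O4)c(/C=C/c5ccc(OCOC)cc5OCOC)c3[C@H]2c2cc(OCOC)cc(OCOC)c2)cc1 | intermediate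
24 | 4-{(E)-2-[(2R,3R,5R,6R)-3,5-bis(3,5-dihydroxyphenyl)-2,6-bis(4-hydroxyphenyl)-2,3,5,6-tetrahydrobenzo[1,2-b:5,4-b']difuran-4-yl]ethenyl}benzene-1,3-diol (not isolated) | Oc1ccc([C@@H]2Oc3cc4c([C@@H](c5cc(O)cc(O)c5)[C@H](c5ccc(O)cc5)O4)c(/C=C/c5ccc(O)cc5O)c3[C@H]2c2cc(O)cc(O)c2)cc1 | intermediate
25 | target CNP0154047.1: compound 24 in which the alkene carbon bearing the 2,4-dihydroxyphenyl group is bonded to C2 of one 3,5-dihydroxyphenyl ring, so that a CH2–CH(aryl) bridge closes a seven-membered ring; both dihydrofuran rings (2R,3R), new benzylic centre R | Oc1ccc([C@@H]2Oc3cc4c5c(c3[C@H]2c2cc(O)cc(O)c2)C[C@H](c2ccc(O)cc2O)c2c(O)cc(O)cc2[C@H]5[C@H](c2ccc(O)cc2)O4)cc1 | target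

Total step count: 13. Longest linear sequence: 9 steps (steps 1, 2, 3, 7, 8, 9, 10, 12 and 13; the branch through steps 4, 5 and 6 is equally long).

Steps most likely to fail

Step 8 (proposed new method). During the warm-up the alkoxide may be lost by retro-addition, by hydride transfer to free aldehyde or by silyl migration from carbon to oxygen before the lithium alkoxide displaces fluoride, and the ratio of trans to cis rings and of the three diastereomers may be unfavourable for isolation. The fallback uses known chemistry, sets out from 12 and comes back at 16: the dianion of 12 is treated with 13 at −78 °C and protonated cold, which gives the isolable bis(carbinol) (4S)-2-{3,5-difluoro-2,6-bis[2-hydroxy-1-[3,5-bis(methoxymethoxy)phenyl]-2-[4-(methoxymethoxy)phenyl]ethyl]-4-(trimethylsilyl)phenyl}-4-isopropyl-4,5-dihydro-1,3-oxazole F1 (lateral lithiation/aldehyde addition). F1 is then cyclised in a separate operation with KOt-Bu in DMF at 60–80 °C, the established intramolecular SNAr etherification of 2-(2-fluoroaryl)ethanols, in the absence of free aldehyde, and 16 is separated from its diastereomers as in the route.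

Step 13. Acid may open a dihydrofuran ring at C2 before the stilbene is protonated, which would divert the cation into five-membered (indane-type) closures, or the arene may attack the wrong face of the benzylic cation. The fallback sets out from 19 and comes back at 25, and it attaches the resorcinol ring last. Wittig reaction of 19 with the ylide from (methoxymethyl)triphenylphosphonium chloride and KOt-Bu gives the enol ether (2R,3R,5R,6R)-4-(2-methoxyethenyl)-3,5-bis[3,5-bis(methoxymethoxy)phenyl]-2,6-bis[4-(methoxymethoxy)phenyl]-8-(trimethylsilyl)-2,3,5,6-tetrahydrobenzo[1,2-b:5,4-b']difuran F2. With HCl in MeOH and an excess of resorcinol the oxocarbenium ion of F2, which forms under much milder acid than the stilbene cation, closes the seven-membered ring onto a neighbouring 3,5-dioxygenated phenyl ring. The resulting benzylic methyl ether then ionises and resorcinol is joined at its C4 from the open face of the ring cation (Friedel–Crafts), while the MOM and silyl groups are lost in the same flask.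

Step 12. Oxidative addition to the electron-rich, ortho-alkoxy aryl bromide and insertion of the hindered styrene may both be slow, so that reduction of 22 or decay of the catalyst wins. The fallback sets out from 19 and comes back at 23. Boron–Wittig olefination of 19 with lithiated bis(pinacolboryl)methane (CH2(Bpin)2, lithium 2,2,6,6-tetramethylpiperidide, THF, −78 °C → rt) gives the alkenylboronate (2R,3R,5R,6R)-3,5-bis[3,5-bis(methoxymethoxy)phenyl]-2,6-bis[4-(methoxymethoxy)phenyl]-4-[(E)-2-(4,4,5,5-tetramethyl-1,3,2-dioxaborolan-2-yl)ethenyl]-8-(trimethylsilyl)-2,3,5,6-tetrahydrobenzo[1,2-b:5,4-b']difuran F3. F3 is joined to 22 by Suzuki–Miyaura coupling (PdCl2(dppf), K3PO4, dioxane/H2O, 80 °C).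

Further compounds
F1 | step 8 | (4S)-2-{3,5-difluoro-2,6-bis[2-hydroxy-1-[3,5-bis(methoxymethoxy)phenyl]-2-[4-(methoxymethoxy)phenyl]ethyl]-4-(trimethylsilyl)phenyl}-4-isopropyl-4,5-dihydro-1,3-oxazole (mixture of carbinol stereoisomers) | CC(C)[C@H]1COC(=N1)c1c(C(c2cc(OCOC)cc(OCOC)c2)C(O)c2ccc(OCOC)cc2)c(F)c([Si](C)(C)C)c(F)c1C(c1cc(OCOC)cc(OCOC)c1)C(O)c1ccc(OCOC)cc1
F2 | step 13 | (2R,3R,5R,6R)-4-(2-methoxyethenyl)-3,5-bis[3,5-bis(methoxymethoxy)phenyl]-2,6-bis[4-(methoxymethoxy)phenyl]-8-(trimethylsilyl)-2,3,5,6-tetrahydrobenzo[1,2-b:5,4-b']difuran (E/Z mixture) | COCOc1ccc([C@@H]2Oc3c([Si](C)(C)C)c4c([C@@H](c5cc(OCOC)cc(OCOC)c5)[C@H](c5ccc(OCOC)cc5)O4)c(C=COC)c3[C@H]2c2cc(OCOC)cc(OCOC)c2)cc1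
F3 | step 12 | (2R,3R,5R,6R)-3,5-bis[3,5-bis(methoxymethoxy)phenyl]-2,6-bis[4-(methoxymethoxy)phenyl]-4-[(E)-2-(4,4,5,5-tetramethyl-1,3,2-dioxaborolan-2-yl)ethenyl]-8-(trimethylsilyl)-2,3,5,6-tetrahydrobenzo[1,2-b:5,4-b']difuran | COCOc1ccc([C@@H]2Oc3c([Si](C)(C)C)c4c([C@@H](c5cc(OCOC)cc(OCOC)c5)[C@H](c5ccc(OCOC)cc5)O4)c(/C=C/B5OC(C)(C)C(C)(C)O5)c3[C@H]2c2cc(OCOC)cc(OCOC)c2)cc1
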